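**Strategy.** The pyranone of the chromone is traced back to an isoxazole: chromone C4, C3 and C2, oxygenated at C4 and C2 and lying between ring A and the arylethyl chain, map onto C3, C4 and C5 of a 3-aryl-5-alkylisoxazole. Cycloaddition of a ring A nitrile oxide to a terminal alkyne creates the C4–C3 bond and the C2–O bond at once and stores the 1,3-dioxygenated chain in a robust aromatic ring. The partners are an O-benzylated 2-hydroxy-4,5-dimethoxybenzaldoxime and 4-(3-benzyloxy-4-methoxyphenyl)but-1-yne. One hydrogenation then breaks the N–O bond and both benzyl ethers, and acid closes the pyranone.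

Key step: step 6

Remark on the chemistry: 3-benzyloxy-4-methoxybenzaldehyde (O-benzylisovanillin) is taken as a catalogue compound; if it had to be made, one Williamson step from isovanillin and benzyl bromide would supply it.

**Route**

Step 1
Reactants: 1 2-hydroxy-4,5-dimethoxybenzaldehyde; 2 benzyl bromide
Product: 3 2-(benzyloxy)-4,5-dimethoxybenzaldehyde
Conditions: BnBr, K2CO3, DMF, 60 °C
Reagents that add atoms: benzyl bromide, BrCc1ccccc1
Why: Williamson ether synthesis, in which the phenoxide (although hydrogen-bonded to the ortho formyl group) should be alkylated cleanly by the reactive benzylic bromide in a polar aprotic solvent while carbonate leaves the aldehyde untouched.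

Step 2
Reactants: 3 2-(benzyloxy)-4,5-dimethoxybenzaldehyde
Product: 4 (E)-2-(benzyloxy)-4,5-dimethoxybenzaldehyde oxime
Conditions: NH2OH·HCl, NaOAc, EtOH/H2O, rt
Reagents that add atoms: hydroxylamine hydrochloride, Cl.NO
Why: Oxime condensation of an aryl aldehyde, which should give the thermodynamically preferred E-aldoxime; the C=N geometry is erased in any case when the nitrile oxide is formed.

Step 3
Reactants: 5 3-(benzyloxy)-4-methoxybenzaldehyde
Product: 6 [3-(benzyloxy)-4-methoxyphenyl]methanol
Conditions: NaBH4, MeOH, 0 °C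
Reagents that add atoms: none
Why: Borohydride reduction of an aryl aldehyde to the benzylic alcohol, to which the benzyl and methyl aryl ethers are inert.

Step 4
Reactants: 6 [3-(benzyloxy)-4-methoxyphenyl]methanol
Product: 7 2-(benzyloxy)-4-(bromomethyl)-1-methoxybenzene
Conditions: PBr3, CH2Cl2, 0 °C; used crude at once
Reagents that add atoms: phosphorus tribromide, BrP(Br)Br
Why: Bromination of a benzylic alcohol through its phosphite ester and displacement by bromide, accelerated by the para methoxy group and cold enough to spare the benzyl ether; the labile bromide is not stored.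

Step 5
Reactants: 7 2-(benzyloxy)-4-(bromomethyl)-1-methoxybenzene; 8 1-(trimethylsilyl)propyne
Product: 10 4-(3-benzyloxy-4-methoxyphenyl)but-1-yne, via silylated alkyne 9 (not isolated)
Conditions: 8 (slight excess over base), n-BuLi, THF, −78 → −40 °C; then 7, −78 → 0 °C; then MeOH, K2CO3, rt
Reagents that add atoms: 1-(trimethylsilyl)propyne, CC#C[Si](C)(C)C
Why: SN2 alkylation of 3-lithio-1-(trimethylsilyl)propyne by the benzylic bromide, in which the silyl group steers the ambident propargyl/allenyl anion to react at its CH2 end, followed in the same flask by base-mediated methanolysis of the alkynyl C–Si bond to free the terminal alkyne.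

Step 6
Reactants: 4 (E)-2-(benzyloxy)-4,5-dimethoxybenzaldehyde oxime; 10 4-(3-benzyloxy-4-methoxyphenyl)but-1-yne
Product: 13 3-(2-benzyloxy-4,5-dimethoxyphenyl)-5-[2-(3-benzyloxy-4-methoxyphenyl)ethyl]isoxazole, via hydroximoyl chloride 11 (not isolated), via nitrile oxide 12 (not isolated)
Conditions: 4 (slight excess), aq NaOCl (added dropwise over hours), Et3N (cat.), CH2Cl2, 0 °C → rt
Reagents that add atoms: none
Why: Hypochlorite chlorinates the aldoxime carbon to hydroximoyl chloride 11, which loses HCl at the basic interface to give nitrile oxide 12, and this dipole adds across the C≡C bond of 10 in a concerted, asynchronous, suprafacial (3+2) cycloaddition in which the dipole carbon joins the terminal CH and the dipole oxygen joins the internal alkyne carbon. This is the Huisgen 1,3-dipolar cycloaddition of an aryl nitrile oxide to a monosubstituted alkyne with in situ bleach generation of the dipole, a standard entry to 3,5-disubstituted isoxazoles. The isoxazole ring is closed intermolecularly by the cycloaddition itself, its C3–C4 and O1–C5 bonds forming in the same event, and it is aromatic as formed, so no later oxidation is needed. No stereocentre is created. The 3,5-isomer should prevail over the 3,4-isomer because the unhindered CH terminus of the alkyne carries the larger frontier-orbital coefficient and meets the aryl-bearing dipole carbon, while dimerisation to the furoxan is held back by the slow addition of bleach, which keeps the dipole concentration low, and by the ortho benzyloxy group, which shields the nitrile oxide carbon. The benzyl and methyl aryl ethers of both partners are inert to cold alkaline hypochlorite.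

Step 7
Reactants: 13 3-(2-benzyloxy-4,5-dimethoxyphenyl)-5-[2-(3-benzyloxy-4-methoxyphenyl)ethyl]isoxazole
Product: 16 2-[2-(3-hydroxy-4-methoxyphenyl)ethyl]-6,7-dimethoxy-4H-chromen-4-one, via enaminone diphenol 14 (not isolated), via hydroxyaryl diketone 15 (not isolated)
Conditions: H2 (1 atm), Pd/C, EtOAc/EtOH, rt; filter; then 2 M aq HCl, EtOH, reflux
Reagents that add atoms: water, O
Why: Catalytic hydrogenolysis should cleave the weak isoxazole N–O bond to the Z-β-enaminone and both O-benzyl ethers in one operation, and once the catalyst is removed aqueous acid hydrolyses the vinylogous amide to the o-hydroxyaryl 1,3-diketone, whose ring A phenol adds to the C2 ketone and dehydrates (the acid cyclodehydration that ends a Baker–Venkataraman chromone synthesis), so the chromone C2=C3 bond appears only after hydrogen and palladium are gone.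

**Compound list**

1 | 2-hydroxy-4,5-dimethoxybenzaldehyde | COc1cc(O)c(C=O)cc1OC | starting material
2 | benzyl bromide | BrCc1ccccc1 | starting material
3 | 2-(benzyloxy)-4,5-dimethoxybenzaldehyde | COc1cc(OCc2ccccc2)c(C=O)cc1OC | intermediate
4 | (E)-2-(benzyloxy)-4,5-dimethoxybenzaldehyde oxime | O/N=C/c1cc(OC)c(OC)cc1OCc1ccccc1 | intermediate
5 | 3-(benzyloxy)-4-methoxybenzaldehyde | COc1ccc(C=O)cc1OCc1ccccc1 | starting material
6 | [3-(benzyloxy)-4-methoxyphenyl]methanol | COc1ccc(CO)cc1OCc1ccccc1 | intermediate
7 | 2-(benzyloxy)-4-(bromomethyl)-1-methoxybenzene | COc1ccc(CBr)cc1OCc1ccccc1 | intermediate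
8 | 1-(trimethylsilyl)propyne | CC#C[Si](C)(C)C | starting material
9 | [4-(3-benzyloxy-4-methoxyphenyl)but-1-yn-1-yl]trimethylsilane (silylated alkyne, not isolated) | COc1ccc(CCC#C[Si](C)(C)C)cc1OCc1ccccc1 | intermediate
10 | 4-(3-benzyloxy-4-methoxyphenyl)but-1-yne | C#CCCc1ccc(OC)c(OCc2ccccc2)c1 | intermediate
11 | (Z)-2-(benzyloxy)-N-hydroxy-4,5-dimethoxybenzimidoyl chloride (hydroximoyl chloride, not isolated) | O/N=C(\Cl)c1cc(OC)c(OC)cc1OCc1ccccc1 | intermediate
12 | 2-(benzyloxy)-4,5-dimethoxybenzonitrile oxide (not isolated) | [O-][N+]#Cc1cc(OC)c(OC)cc1OCc1ccccc1 | intermediate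
13 | 3-(2-benzyloxy-4,5-dimethoxyphenyl)-5-[2-(3-benzyloxy-4-methoxyphenyl)ethyl]isoxazole | COc1ccc(CCc2cc(-c3cc(OC)c(OC)cc3OCc3ccccc3)no2)cc1OCc1ccccc1 | intermediate
14 | (Z)-1-amino-1-(2-hydroxy-4,5-dimethoxyphenyl)-5-(3-hydroxy-4-methoxyphenyl)pent-1-en-3-one (enaminone diphenol, not isolated) | COc1ccc(CCC(=O)/C=C(\N)c2cc(OC)c(OC)cc2O)cc1O | intermediate
15 | 1-(2-hydroxy-4,5-dimethoxyphenyl)-5-(3-hydroxy-4-methoxyphenyl)pentane-1,3-dione (not isolated) | COc1ccc(CCC(=O)CC(=O)c2cc(OC)c(OC)cc2O)cc1O | intermediate
16 | 2-[2-(3-hydroxy-4-methoxyphenyl)ethyl]-6,7-dimethoxy-4H-chromen-4-one | COc1ccc(CCc2cc(=O)c3cc(OC)c(OC)cc3o2)cc1O | target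

**Step count.** Total: 7 steps. Longest linear sequence: 5 steps (5 → 6 → 7 → 10 → 13 → 16).

**Steps most likely to fail**

Step 6. The nitrile oxide may dimerise to the furoxan faster than it adds to the unactivated alkyl alkyne, or hypochlorite may chlorinate the electron-rich ring A. The fallback avoids the dipole altogether; it sets out from alkyne 10 and aldehyde 3 and rejoins the route at target 16. The lithium acetylide of 10 (n-BuLi, THF, −78 °C) is added to 3 to give racemic 1-(2-benzyloxy-4,5-dimethoxyphenyl)-5-(3-benzyloxy-4-methoxyphenyl)pent-2-yn-1-ol F1. MnO2 in CH2Cl2 should oxidise this to 1-(2-benzyloxy-4,5-dimethoxyphenyl)-5-(3-benzyloxy-4-methoxyphenyl)pent-2-yn-1-one F2. Conjugate addition of diethylamine in EtOH at rt should give (E)-1-(2-benzyloxy-4,5-dimethoxyphenyl)-5-(3-benzyloxy-4-methoxyphenyl)-3-(diethylamino)pent-2-en-1-one F3. Hydrogenolysis (H2, Pd/C, EtOAc), to which the vinylogous amide is resistant, then frees both phenols as (E)-3-(diethylamino)-1-(2-hydroxy-4,5-dimethoxyphenyl)-5-(3-hydroxy-4-methoxyphenyl)pent-2-en-1-one F4. After filtration, warming in aqueous HCl/EtOH lets the ring A phenol displace diethylamine by addition–elimination and closes the pyranone to 16.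

Step 5. Halogen–lithium exchange may lead to Wurtz-type homocoupling of the electron-rich benzylic bromide, or the ambident anion may react through its allenyl terminus. The fallback builds the alkyne by one-carbon homologation of an aldehyde; it sets out from bromide 7 and rejoins the route at alkyne 10. Lithiated acetonitrile (MeCN, LiN(i-Pr)2, THF, −78 °C, in excess) is alkylated by 7 to give 3-(3-benzyloxy-4-methoxyphenyl)propanenitrile F5. Partial reduction with i-Bu2AlH (toluene, −78 °C) and acidic hydrolysis of the aluminium imine gives 3-(3-benzyloxy-4-methoxyphenyl)propanal F6. Ohira–Bestmann homologation (dimethyl (1-diazo-2-oxopropyl)phosphonate, K2CO3, MeOH, rt) then delivers 10.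

Step 7. Hydrogenolysis of the N–O bond on palladium may stall after the benzyl ethers have gone, or run on to saturate the enaminone C=C bond. The fallback separates ring opening from deprotection and uses no hydrogen; it sets out from isoxazole 13 and rejoins the route at enaminone 14. Mo(CO)6 in wet MeCN at reflux cleaves the N–O bond reductively without touching the benzyl ethers and should give (Z)-1-amino-1-(2-benzyloxy-4,5-dimethoxyphenyl)-5-(3-benzyloxy-4-methoxyphenyl)pent-1-en-3-one F7. BCl3 with pentamethylbenzene as cation scavenger (CH2Cl2, −78 °C) removes both benzyl groups and spares the methyl ethers, giving 14, which is cyclised with aqueous HCl as in step 7.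

**Further compounds**

F1 | step 6 | 1-(2-benzyloxy-4,5-dimethoxyphenyl)-5-(3-benzyloxy-4-methoxyphenyl)pent-2-yn-1-ol (racemic) | COc1ccc(CCC#CC(O)c2cc(OC)c(OC)cc2OCc2ccccc2)cc1OCc1ccccc1
F2 | step 6 | 1-(2-benzyloxy-4,5-dimethoxyphenyl)-5-(3-benzyloxy-4-methoxyphenyl)pent-2-yn-1-one | COc1ccc(CCC#CC(=O)c2cc(OC)c(OC)cc2OCc2ccccc2)cc1OCc1ccccc1
F3 | step 6 | (E)-1-(2-benzyloxy-4,5-dimethoxyphenyl)-5-(3-benzyloxy-4-methoxyphenyl)-3-(diethylamino)pent-2-en-1-one | CCN(CC)/C(CCc1ccc(OC)c(OCc2ccccc2)c1)=C/C(=O)c1cc(OC)c(OC)cc1OCc1ccccc1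
F4 | step 6 | (E)-3-(diethylamino)-1-(2-hydroxy-4,5-dimethoxyphenyl)-5-(3-hydroxy-4-methoxyphenyl)pent-2-en-1-one | CCN(CC)/C(CCc1ccc(OC)c(O)c1)=C/C(=O)c1cc(OC)c(OC)cc1O
F5 | step 5 | 3-(3-benzyloxy-4-methoxyphenyl)propanenitrile | COc1ccc(CCC#N)cc1OCc1ccccc1
F6 | step 5 | 3-(3-benzyloxy-4-methoxyphenyl)propanal | COc1ccc(CCC=O)cc1OCc1ccccc1
F7 | step 7 | (Z)-1-amino-1-(2-benzyloxy-4,5-dimethoxyphenyl)-5-(3-benzyloxy-4-methoxyphenyl)pent-1-en-3-one | COc1ccc(CCC(=O)/C=C(\N)c2cc(OC)c(OC)cc2OCc2ccccc2)cc1OCc1ccccc1
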